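## Analysis of the target

The target 15 is an open-chain 1,7-diarylheptan-3-one. The chain C1–C7 carries ring B (4-hydroxy-3,5-dimethoxyphenyl) on C1 and ring A (4-hydroxy-3-methoxyphenyl) on C7, a ketone at C3 and a secondary alcohol at C5; no ring has to be closed. C5 is the only stereocentre and is R (OH > C4H2–C3=O > C6H2 > H); with no neighbouring stereocentre to relay chirality, it must be set by a reagent or catalyst. The feature the route is built on is the two-carbon unit C4–C5: C5 carries the oxygen and the alkyl arm C6–C7–ring A, and C4 carries the acyl group C3(=O)–C2–C1–ring B. That is exactly the pattern left when a vinyl group takes up an alkyl group, a heteroatom and an acyl group. The β-hydroxy ketone is the sensitive part: acid, base or heat eliminate water across C4–C5 to the conjugated enone, and base can also cleave C4–C5 by retro-aldol reaction; both erase the stereocentre. The two phenols are acidic and their rings are easily oxidised, so they must be masked against boranes and organolithium reagents and freed at the end under neutral conditions. The synthesis is hard for two reasons: the arms on C3 and C5 are both 2-arylethyl groups that differ only in one methoxy group of ring B, so a 1,3-dicarbonyl precursor offers nothing to tell C3 from C5; and the classical C4–C5 aldol is an acetate-type aldol with an unbranched, enolisable aldehyde, the class with the weakest stereocontrol.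

## Retrosynthetic reasoning

**15 to 14.** The two phenolic O–H bonds are traced back to benzyl ethers in 14. Hydrogenolysis is neutral, so the last step cannot dehydrate or cleave the β-hydroxy ketone, and benzyl ethers survive borane, organolithium, nickel and acid chloride chemistry. The forward reaction must cleave two aryl O–CH2Ph bonds without touching C5–O or C3=O.

**14 to 13.** The C5–O bond is traced back to a C5–B bond in the β-boryl ketone 13. Boron marks C5, and only C5, as the future carbinol, so C3 and C5 are never alike in this route. Oxidation of a C–B bond goes with retention, so the stereochemical problem becomes that of making the C5–B centre.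

**13 to 12 and 9 (key disconnection).** Two C–C bonds are cut at once, C3–C4 and C5–C6. C4–C5 is left as the vinyl group of the four-coordinate borate 12, C6 returns to boron as a B-alkyl group, and C3 becomes the carbonyl carbon of the acid chloride 9. These cuts flank the two functional carbons with natural polarity: C3 is an acyl electrophile and C6 a migrating alkyl group on boron. No enolate is needed, so there is no C2/C4 regiochemistry problem, and no enolisable aldehyde is needed. The skeleton is joined from three achiral pieces, and the only stereocentre is set in the same operation. The forward reaction must deliver a nickel-bound acyl group to C4 and make the C6 alkyl group migrate from boron to C5 on one face of the vinyl group.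

**12 to 11 and 10, and 11 to 2.** The B–vinyl bond of 12 is cut to the trialkylborane 11 and vinyllithium 10. The B–C6 and C7–H bonds of 11 are cut by retro-hydroboration to the styrene 2. The whole ring A arm is thus just a vinyl group on the arene; the forward hydroboration must place boron on the terminal carbon with a bicyclic dialkylborane.

**2 to 1; 9 to 8 to 4 and 5 to 3.** Styrene 2 is the benzyl ether of the commercial phenol 1. Acid chloride 9 comes from acid 8. The C1–C2 bond of 8 is cut by a reductive Knoevenagel disconnection to aldehyde 4 and Meldrum's acid 5, which supplies C2 and C3; 4 is the benzyl ether of syringaldehyde 3. All carbons of the target thus come from 1 (ring A, C7, C6), 10 (C5, C4), 5 (C3, C2) and 3 (C1, ring B).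

## Alternatives that were turned down

**Alternative 1:** Disconnection of C4–C5, the textbook aldol. The forward key step is enolisation of methyl ketone A1 on its methyl side with a chiral dialkylboron chloride and an amine, followed by addition to aldehyde A2. It was turned down for four reasons. A1 has two enolisable positions (C4 and C2) of nearly equal acidity, so regiocontrol rests on kinetics alone. The enolate has no substituent on C4, so the cyclic transition state lacks the element that normally transmits chirality, and the unbranched A2 offers little steric differentiation. A2 is an enolisable, self-condensing aldehyde that needs its own redox adjustments. The chiral controller is stoichiometric. With three steps to each partner, the route would be about eight steps for one C–C bond and a stereocentre of doubtful purity.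

**Alternative 2:** Disconnection of C5–O. The forward key step is a copper-catalysed enantioselective conjugate borylation of the E-enone A3, followed by oxidation in the same flask. The stereochemical precedent is good, but the key step forms no C–C bond. A3 already holds the complete C22 skeleton, so both arms and their union by olefination or metathesis must be paid for beforehand, and the key-step precursor is no simpler than its product. The route would be eight to nine steps. It is kept as the fallback for the key step.

**Alternative 3:** Disconnection of C5–H. The forward key step is mono-reduction of the 1,3-diketone A4 by a ketoreductase (alcohol dehydrogenase class) or a ruthenium–bisphosphine hydrogenation catalyst. It was turned down because the carbonyl groups at C3 and C5 of A4 have identical neighbours out to the aryl rings and differ only in one remote methoxy group on ring B. A4 is also largely enolised across C3–C5. No steric or electronic argument predicts that a catalyst or an enzyme pocket would reduce C5 and not C3, reduction at C3 would give a constitutional isomer hardly separable from the target, and a second reduction of the remaining carbonyl is a further loss channel. The entire regio- and stereochemical burden would rest on a recognition event that cannot be defended in advance.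

Key step: step 5

Remark on the chemistry (assumption): vinyllithium 10 is taken as a titrated, halide-free THF solution, made beforehand in the standard way from tetravinylstannane and n-butyllithium; this reagent preparation is not counted as a step. The sense of induction of the chiral diamine in step 5 cannot be derived safely from a model, so the antipode that gives 5R is to be fixed in a first run (both antipodes are available).

## Route

Step 1
Reactants: 1 2-methoxy-4-vinylphenol (4-vinylguaiacol)
Product: 2 1-(benzyloxy)-2-methoxy-4-vinylbenzene
Conditions: BnBr (1.1 equiv), K2CO3 (1.5 equiv), DMF, rt, dark, trace BHT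
Reagents that add atoms: benzyl bromide, BrCc1ccccc1
Why: Williamson ether synthesis on the phenoxide; room temperature and a radical inhibitor should keep the styrene from polymerising, and the benzyl ether removes the acidic O–H that would consume the borane and the organolithium of step 5.

Step 2
Reactants: 3 4-hydroxy-3,5-dimethoxybenzaldehyde (syringaldehyde)
Product: 4 4-(benzyloxy)-3,5-dimethoxybenzaldehyde
Conditions: BnBr (1.2 equiv), K2CO3 (2 equiv), DMF, 60 °C
Reagents that add atoms: benzyl bromide, BrCc1ccccc1
Why: Williamson ether synthesis; the phenoxide flanked by two methoxy groups is hindered but reacts cleanly with an unhindered benzylic bromide in a polar aprotic solvent.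

Step 3
Reactants: 4 4-(benzyloxy)-3,5-dimethoxybenzaldehyde; 5 2,2-dimethyl-1,3-dioxane-4,6-dione (Meldrum's acid)
Product: 8 3-[4-(benzyloxy)-3,5-dimethoxyphenyl]propanoic acid, via arylidene Meldrum's acid 6 (not isolated), via arylmethyl Meldrum's acid 7 (not isolated)
Conditions: HCO2H/Et3N (5:2, solvent and reductant), 95–100 °C; then aq HCl, 0 °C
Reagents that add atoms: none
Why: One-pot reductive Knoevenagel condensation: condensation gives the doubly activated alkene 6, formate transfers hydride to its benzylic carbon to give 7, and the hot medium opens the dioxanedione and decarboxylates it to the propanoic acid; no metal catalyst is present, so the benzyl ether should stay intact.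

Step 4
Reactants: 8 3-[4-(benzyloxy)-3,5-dimethoxyphenyl]propanoic acid
Product: 9 3-[4-(benzyloxy)-3,5-dimethoxyphenyl]propanoyl chloride
Conditions: (COCl)2 (1.3 equiv), DMF (cat.), CH2Cl2, 0 °C to rt; evaporate with toluene, use crude at once
Reagents that add atoms: oxalyl chloride, ClC(=O)C(=O)Cl
Why: Acid chloride formation through the catalytic chloroiminium (Vilsmeier-type) species; the Lewis-acid-free, low-temperature conditions should avoid Friedel–Crafts ring closure onto the electron-rich ring B.

Step 5
Reactants: 2 1-(benzyloxy)-2-methoxy-4-vinylbenzene; 9 3-[4-(benzyloxy)-3,5-dimethoxyphenyl]propanoyl chloride; 10 vinyllithium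
Product: 14 (5R)-7-[4-(benzyloxy)-3-methoxyphenyl]-1-[4-(benzyloxy)-3,5-dimethoxyphenyl]-5-hydroxyheptan-3-one, via alkylborane 11 (not isolated), via lithium vinylborate 12 (not isolated), via boryl ketone 13 (not isolated)
Conditions: 2 (1.1 equiv), 9-BBN dimer (0.55 equiv), THF, rt; 10 (1.1 equiv), 0 °C; NiBr2·glyme (10 mol %), one antipode of N,N'-dimethyl-1,2-diphenylethane-1,2-diamine (12 mol %, the one leading to 5R), 9 (1.0 equiv, added cold), THF, 0 °C to rt; then pH 7 phosphate buffer, 30 % aq H2O2, 0 °C to rt
Reagents that add atoms: hydrogen peroxide, OO (the oxygen on C5 of 14); 9-borabicyclo[3.3.1]nonane, [BH]1C2CCCC1CCC2 (its boron and ring are carried only in 11, 12 and 13)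
Why: 9-BBN adds across the vinyl group of 2 with boron on the terminal carbon (C6) to give 11, and 10 adds to boron to give the four-coordinate vinyl borate 12. A zerovalent nickel–diamine species, formed from the divalent nickel salt by a little of the borate, inserts into the C–Cl bond of 9; the acylnickel binds the vinyl π-bond of 12 and induces a 1,2-metallate shift in which the 2-arylethyl group moves from boron to C5 while nickel bonds to C4, and reductive elimination then forms C3–C4 to give 13. The closest known reaction type is the nickel-catalysed enantioselective conjunctive cross-coupling of 9-BBN-derived vinyl borates with acid chlorides or anhydrides, followed by oxidation to the β-hydroxy ketone. No ring is closed. C5 is the only new stereocentre; it is set in the metallate shift by the chiral diamine on nickel, which decides which face of the vinyl group nickel takes (pure catalyst control, since all three components are achiral), and buffered peroxide then replaces boron by oxygen with retention, so that 5R in 13 becomes 5R in 14. The step needs migration of the exocyclic 2-arylethyl group and not of a ring carbon of the bicycle, which the rigid bicyclo[3.3.1]nonane frame secures, and it needs acyl transfer to C4 through the shift and not direct transfer of the vinyl group to the acylnickel, which the poorly transmetalating four-coordinate borate and the diamine ligand favour. Uncatalysed acylation of 12 by 9 would give racemic product and is held back by adding 9 cold to the solution that already holds the catalyst.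

Step 6
Reactants: 14 (5R)-7-[4-(benzyloxy)-3-methoxyphenyl]-1-[4-(benzyloxy)-3,5-dimethoxyphenyl]-5-hydroxyheptan-3-one
Product: 15 (5R)-5-hydroxy-1-(4-hydroxy-3,5-dimethoxyphenyl)-7-(4-hydroxy-3-methoxyphenyl)heptan-3-one (CNP0252358.1)
Conditions: H2 (1 atm), Pd/C (10 wt % Pd), EtOAc, rt
Reagents that add atoms: none
Why: Hydrogenolysis of the two aryl benzyl ethers under neutral conditions; the β-hydroxy ketone has no benzylic C–O bond and an unactivated dialkyl ketone is not reduced over palladium at 1 atm, so C5 should keep its configuration and no dehydration or retro-aldol pathway is opened.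

## Compound list

1 | 2-methoxy-4-vinylphenol (4-vinylguaiacol) | C=Cc1ccc(O)c(OC)c1 | starting material
2 | 1-(benzyloxy)-2-methoxy-4-vinylbenzene | C=Cc1ccc(OCc2ccccc2)c(OC)c1 | intermediate
3 | 4-hydroxy-3,5-dimethoxybenzaldehyde (syringaldehyde) | COc1cc(C=O)cc(OC)c1O | starting material
4 | 4-(benzyloxy)-3,5-dimethoxybenzaldehyde | COc1cc(C=O)cc(OC)c1OCc1ccccc1 | intermediate
5 | 2,2-dimethyl-1,3-dioxane-4,6-dione (Meldrum's acid) | CC1(C)OC(=O)CC(=O)O1 | starting material
6 | 5-[4-(benzyloxy)-3,5-dimethoxybenzylidene]-2,2-dimethyl-1,3-dioxane-4,6-dione | COc1cc(C=C2C(=O)OC(C)(C)OC2=O)cc(OC)c1OCc1ccccc1 | intermediate (not isolated)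
7 | 5-[4-(benzyloxy)-3,5-dimethoxybenzyl]-2,2-dimethyl-1,3-dioxane-4,6-dione | COc1cc(CC2C(=O)OC(C)(C)OC2=O)cc(OC)c1OCc1ccccc1 | intermediate (not isolated)
8 | 3-[4-(benzyloxy)-3,5-dimethoxyphenyl]propanoic acid | COc1cc(CCC(=O)O)cc(OC)c1OCc1ccccc1 | intermediate
9 | 3-[4-(benzyloxy)-3,5-dimethoxyphenyl]propanoyl chloride | COc1cc(CCC(=O)Cl)cc(OC)c1OCc1ccccc1 | intermediate
10 | vinyllithium | [Li]C=C | starting material
11 | 9-{2-[4-(benzyloxy)-3-methoxyphenyl]ethyl}-9-borabicyclo[3.3.1]nonane | COc1cc(CCB2C3CCCC2CCC3)ccc1OCc1ccccc1 | intermediate (not isolated)
12 | lithium 9-{2-[4-(benzyloxy)-3-methoxyphenyl]ethyl}-9-vinyl-9-boratabicyclo[3.3.1]nonane | [Li+].C=C[B-]1(CCc2ccc(OCc3ccccc3)c(OC)c2)C2CCCC1CCC2 | intermediate (not isolated)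
13 | (5R)-7-[4-(benzyloxy)-3-methoxyphenyl]-1-[4-(benzyloxy)-3,5-dimethoxyphenyl]-5-(9-borabicyclo[3.3.1]nonan-9-yl)heptan-3-one | COc1cc(CC[C@@H](B2C3CCCC2CCC3)CC(=O)CCc2cc(OC)c(OCc3ccccc3)c(OC)c2)ccc1OCc1ccccc1 | intermediate (not isolated)
14 | (5R)-7-[4-(benzyloxy)-3-methoxyphenyl]-1-[4-(benzyloxy)-3,5-dimethoxyphenyl]-5-hydroxyheptan-3-one | COc1cc(CC[C@@H](O)CC(=O)CCc2cc(OC)c(OCc3ccccc3)c(OC)c2)ccc1OCc1ccccc1 | intermediate
15 | (5R)-5-hydroxy-1-(4-hydroxy-3,5-dimethoxyphenyl)-7-(4-hydroxy-3-methoxyphenyl)heptan-3-one | COc1cc(CC[C@@H](O)CC(=O)CCc2cc(OC)c(O)c(OC)c2)ccc1O | target

## Step count and least certain steps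

Total: 6 steps. Longest linear sequence: 5 steps (3 to 4 to 8 to 9 to 14 to 15, steps 2, 3, 4, 5 and 6); step 1 is the single step of the second branch.

**Step 5 (key step).** Four things may go wrong.
- Face discrimination by the diamine–nickel catalyst may be insufficient for this flexible aliphatic acid chloride.
- Uncatalysed acylation of the borate would feed racemic material into the product.
- Direct transfer of the vinyl group to the acylnickel, without the metallate shift, would give an enone and waste both partners.
- Loss of water across C4–C5 may occur during the oxidative work-up if the pH drifts upward.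

The enantiomeric purity of 14 is to be checked on a chiral phase before step 6. The fallback abandons the three-component union and sets C5 by conjugate borylation of a preformed enone; it sets out from 11 (made from 2 as in step 5) and from 9 and comes back to the route at 14. Borane 11 is coupled with vinyl bromide in a B-alkyl Suzuki–Miyaura reaction (PdCl2(dppf), aq K3PO4, THF/DMF) to 1-(benzyloxy)-4-(but-3-en-1-yl)-2-methoxybenzene F1. Acid chloride 9 is coupled with tributyl(vinyl)stannane (PdCl2(PPh3)2 cat., THF) to the vinyl ketone 5-[4-(benzyloxy)-3,5-dimethoxyphenyl]pent-1-en-3-one F2. Cross-metathesis of F1 with F2 (second-generation Grubbs catalyst, CH2Cl2, 40 °C) should give the E-enone A3. Copper-catalysed enantioselective conjugate borylation of A3 (CuCl, NaOtBu, a Josiphos-type ferrocenyl bisphosphine, B2pin2, MeOH, THF) should give the pinacol boronate (5R)-7-[4-(benzyloxy)-3-methoxyphenyl]-1-[4-(benzyloxy)-3,5-dimethoxyphenyl]-5-(4,4,5,5-tetramethyl-1,3,2-dioxaborolan-2-yl)heptan-3-one F3, and NaBO3·4H2O in THF/water oxidises it with retention to 14.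

**Step 3.** Hydride transfer from formate to the electron-rich arylidene intermediate may be slow, so that condensation outruns reduction, and decarboxylation may stay incomplete; both would leave mixtures that are hard to purify as acids. The fallback separates C–C bond formation from reduction; it sets out from 4 and comes back at 8. Doebner–Knoevenagel condensation of 4 with malonic acid (pyridine, piperidine cat., 90 °C) passes through 2-[4-(benzyloxy)-3,5-dimethoxybenzylidene]propanedioic acid F4, which loses carbon dioxide in the same flask, to (E)-3-[4-(benzyloxy)-3,5-dimethoxyphenyl]prop-2-enoic acid F5. Hydrogenation of the C=C bond over Pd/C moderated with Ph2S (H2, 1 atm, EtOAc), conditions under which aryl benzyl ethers are kept, then gives 8.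

**Step 4.** Intramolecular Friedel–Crafts acylation onto ring B may occur, because the ring position next to the chain is activated by one ortho and one para methoxy group and hydrogen chloride is formed in the step; hydrolysis of the acid chloride on handling is the second risk. The fallback avoids the acid chloride altogether; it sets out from 8 and comes back at 14. Acid 8 is dehydrated with DCC (0.5 equiv, CH2Cl2, 0 °C) to the symmetrical anhydride 3-[4-(benzyloxy)-3,5-dimethoxyphenyl]propanoic anhydride F6, which is filtered from the urea and used in step 5 in place of 9. Anhydrides are competent acyl donors in this coupling, no hydrogen chloride is ever present, and the half of the acyl component that leaves as carboxylate is recovered as 8.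

## Further compounds

F1 | step 5 | 1-(benzyloxy)-4-(but-3-en-1-yl)-2-methoxybenzene | C=CCCc1ccc(OCc2ccccc2)c(OC)c1
F2 | step 5 | 5-[4-(benzyloxy)-3,5-dimethoxyphenyl]pent-1-en-3-one | C=CC(=O)CCc1cc(OC)c(OCc2ccccc2)c(OC)c1
F3 | step 5 | (5R)-7-[4-(benzyloxy)-3-methoxyphenyl]-1-[4-(benzyloxy)-3,5-dimethoxyphenyl]-5-(4,4,5,5-tetramethyl-1,3,2-dioxaborolan-2-yl)heptan-3-one | COc1cc(CC[C@@H](B2OC(C)(C)C(C)(C)O2)CC(=O)CCc2cc(OC)c(OCc3ccccc3)c(OC)c2)ccc1OCc1ccccc1
F4 | step 3 | 2-[4-(benzyloxy)-3,5-dimethoxybenzylidene]propanedioic acid | COc1cc(C=C(C(=O)O)C(=O)O)cc(OC)c1OCc1ccccc1
F5 | step 3 | (E)-3-[4-(benzyloxy)-3,5-dimethoxyphenyl]prop-2-enoic acid | COc1cc(/C=C/C(=O)O)cc(OC)c1OCc1ccccc1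
F6 | step 4 | 3-[4-(benzyloxy)-3,5-dimethoxyphenyl]propanoic anhydride | COc1cc(CCC(=O)OC(=O)CCc2cc(OC)c(OCc3ccccc3)c(OC)c2)cc(OC)c1OCc1ccccc1
A1 | alternative 1 | 4-[4-(benzyloxy)-3,5-dimethoxyphenyl]butan-2-one | COc1cc(CCC(C)=O)cc(OC)c1OCc1ccccc1
A2 | alternative 1 | 3-[4-(benzyloxy)-3-methoxyphenyl]propanal | COc1cc(CCC=O)ccc1OCc1ccccc1
A3 | alternative 2 | (E)-7-[4-(benzyloxy)-3-methoxyphenyl]-1-[4-(benzyloxy)-3,5-dimethoxyphenyl]hept-4-en-3-one | COc1cc(CC/C=C/C(=O)CCc2cc(OC)c(OCc3ccccc3)c(OC)c2)ccc1OCc1ccccc1
A4 | alternative 3 | 1-(4-hydroxy-3,5-dimethoxyphenyl)-7-(4-hydroxy-3-methoxyphenyl)heptane-3,5-dione | COc1cc(CCC(=O)CC(=O)CCc2cc(OC)c(O)c(OC)c2)ccc1O
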